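**Plan**
- Retrosynthesis: cut the C8 methacrylate first, then the ring bond C8–C9 (chromium allylation with allyl transposition), then the lactone (C6–C7 and O6–C12), then C9–C10 and C1–C10 of the acetoxyallyl unit, back to nerol.
- Forward: nerol is epoxidised, cleaved to the C1 aldehyde and extended by acetate aldol, formylation and enol acetylation. The α-methylene lactone is then annulated on the C6 epoxy aldehyde, the ten-membered ring is closed last at C8–C9, and O8 is acylated.
- Stereochemistry: C4/C5 from Sharpless epoxidation; C6/C7 from a Felkin–Anh-controlled, anti-selective allylboration with a geometry-defined boronate; C8/C9 and the C1=C10 geometry from the chair of the chromium closure with a geometry-defined enol acetate.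

Key step: step 17

Remark: atom labels C1–C15 are the germacrane locants of the target. The C1 carbinol (later bromide) centre is formed as both epimers and is left open in the SMILES, because both epimers give the same allylchromium.

**Step 1**
Reactants: 1 prop-2-yn-1-ol
Product: 2 1-methoxy-4-[(prop-2-yn-1-yloxy)methyl]benzene (PMB propargyl ether)
Conditions: NaH, 4-methoxybenzyl chloride, Bu4NI (cat.), THF, 0 °C → rt
Reagents that add atoms: 4-methoxybenzyl chloride, COc1ccc(CCl)cc1
Why: Williamson ether synthesis in which the sodium alkoxide displaces the benzylic chloride under iodide catalysis.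

**Step 2**
Reactants: 2 PMB propargyl ether
Product: 4 methyl 4-[(4-methoxybenzyl)oxy]but-2-ynoate, via lithium acetylide 3 (not isolated)
Conditions: n-BuLi, THF, −78 °C; ClCO2Me, −78 → 0 °C
Reagents that add atoms: methyl chloroformate, COC(=O)Cl
Why: The terminal alkyne is deprotonated and the lithium acetylide is C-acylated by the chloroformate, the standard route to 2-ynoates.

**Step 3**
Reactants: 4 methyl 4-[(4-methoxybenzyl)oxy]but-2-ynoate
Product: 6 methyl (2Z)-4-[(4-methoxybenzyl)oxy]-2-[(4,4,5,5-tetramethyl-1,3,2-dioxaborolan-2-yl)methyl]but-2-enoate, via vinylalane 5 (not isolated)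
Conditions: iBu2AlH, HMPA, THF, 0 °C; then ICH2Bpin, 0 °C → rt
Reagents that add atoms: 2-(iodomethyl)-4,4,5,5-tetramethyl-1,3,2-dioxaborolane, ICB1OC(C)(C)C(C)(C)O1
Why: Conjugate hydroalumination with the iBu2AlH–HMPA complex adds H and Al cis across the ynoate, and the α-alanyl acrylate is homologated by the iodomethylboronate with retention (electrophilic trapping of an α-metallated acrylate), so CH2OPMB ends cis to the ester and trans to CH2B.

**Step 4**
Reactants: 7 nerol
Product: 8 (2S,3R)-2,3-epoxynerol
Conditions: Ti(OiPr)4 (cat.), L-(+)-diethyl tartrate (cat.), t-BuOOH, 4 Å molecular sieves, CH2Cl2, −20 °C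
Reagents that add atoms: tert-butyl hydroperoxide, CC(C)(C)OO
Why: Sharpless asymmetric epoxidation of the Z allylic alcohol, in which the L-(+)-tartrate ligand directs oxygen to the face that gives the (2S,3R) cis-epoxide and so fixes C4 (R) and C5 (S).

**Step 5**
Reactants: 8 (2S,3R)-2,3-epoxynerol
Product: 9 triethylsilyl ether of 8
Conditions: Et3SiCl, imidazole, CH2Cl2, 0 °C
Reagents that add atoms: chlorotriethylsilane, CC[Si](Cl)(CC)CC
Why: Standard silylation of the primary alcohol, with the triethylsilyl group chosen because it can later be oxidised off directly.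

**Step 6**
Reactants: 9 triethylsilyl ether of 8
Product: 11 3-[(2R,3S)-2-methyl-3-(triethylsilyloxymethyl)oxiran-2-yl]propanal (C1 aldehyde), via ozonide 10 (not isolated)
Conditions: O3, CH2Cl2, −78 °C; PPh3, −78 °C → rt
Reagents that add atoms: ozone, [O-][O+]=O
Why: Ozonolysis of the only alkene with reductive work-up gives the C1 aldehyde and acetone, the epoxide and silyl ether being inert to ozone.

**Step 7**
Reactants: 11 C1 aldehyde; 12 methyl acetate
Product: 14 methyl 3-hydroxy-5-[(2R,3S)-2-methyl-3-(triethylsilyloxymethyl)oxiran-2-yl]pentanoate as both C3 epimers, via lithium enolate of methyl acetate 13 (not isolated)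
Conditions: LiN(iPr)2, THF, −78 °C; aq. NH4Cl
Reagents that add atoms: none
Why: Aldol addition of the lithium ester enolate to the aldehyde forms C1–C10; the new carbinol centre is not controlled and need not be.

**Step 8**
Reactants: 14 β-hydroxy ester
Product: 15 methyl 3-[(tert-butyldimethylsilyl)oxy]-5-[(2R,3S)-2-methyl-3-(triethylsilyloxymethyl)oxiran-2-yl]pentanoate
Conditions: t-BuMe2SiCl, imidazole, DMF, rt
Reagents that add atoms: tert-butyldimethylsilyl chloride, CC(C)(C)[Si](C)(C)Cl
Why: Silylation of the secondary alcohol under mild imidazole conditions that leave the epoxide and the primary triethylsilyl ether untouched.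

**Step 9**
Reactants: 15 silyloxy ester; 16 methyl formate
Product: 18 methyl 3-[(tert-butyldimethylsilyl)oxy]-2-formyl-5-[(2R,3S)-2-methyl-3-(triethylsilyloxymethyl)oxiran-2-yl]pentanoate (in equilibrium with its enol), via lithium ester enolate 17 (not isolated)
Conditions: LiN(iPr)2, THF, −78 °C; HCO2Me, −78 → −30 °C; aq. NH4Cl
Reagents that add atoms: none
Why: Crossed Claisen condensation (formylation) of the ester enolate with methyl formate installs C9 at the aldehyde oxidation level, the enolate being trapped cold before β-elimination of the silyloxy group can occur.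

**Step 10**
Reactants: 18 formyl ester
Product: 19 methyl (2E)-2-(acetoxymethylidene)-3-[(tert-butyldimethylsilyl)oxy]-5-[(2R,3S)-2-methyl-3-(triethylsilyloxymethyl)oxiran-2-yl]pentanoate
Conditions: Ac2O, Et3N, N-methylimidazole (cat.), CH2Cl2, −20 → 0 °C
Reagents that add atoms: acetic anhydride, CC(=O)OC(C)=O
Why: O-Acetylation of the enolised formyl ester under amine (non-chelating) conditions should give the enol acetate with the acetoxy group trans to the ester and cis to C1, the geometry the ring closure needs.

**Step 11**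
Reactants: 19 enol acetate
Product: 21 methyl (2E)-2-(acetoxymethylidene)-3-[(tert-butyldimethylsilyl)oxy]-5-[(2R,3R)-3-formyl-2-methyloxiran-2-yl]pentanoate, via alkoxysulfonium chloride 20 (not isolated)
Conditions: (COCl)2, DMSO, CH2Cl2, −78 → −40 °C; Et3N, −78 → 0 °C
Reagents that add atoms: none
Why: Swern oxidation in which the activated sulfoxide first cleaves the primary triethylsilyl ether, so the protected alcohol goes straight to the α,β-epoxy aldehyde while the secondary silyl ether, enol acetate and epoxide survive.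

**Step 12**
Reactants: 21 epoxy aldehyde; 6 allylboronate
Product: 23 methyl (2E)-2-(acetoxymethylidene)-3-[(tert-butyldimethylsilyl)oxy]-5-[(2R,3S)-3-{(2S,3R)-3-[(4-methoxybenzyloxy)methyl]-4-methylidene-5-oxooxolan-2-yl}-2-methyloxiran-2-yl]pentanoate, via pinacol borate 22 (not isolated)
Conditions: toluene, 80 °C, sealed tube
Reagents that add atoms: none
Why: Thermal allylboration through a closed chair, in which the CH2OPMB group trans to CH2B (E-crotyl-type reagent) gives the anti C6/C7 pair, Felkin–Anh attack anti to the epoxide C–O bond sets C6 (S), and the borate then closes onto the neighbouring methyl ester to give the trans α-methylene lactone (C7 R).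

**Step 13**
Reactants: 23 lactone
Product: 24 methyl (2E)-2-(acetoxymethylidene)-3-hydroxy-5-[(2R,3S)-3-{(2S,3R)-3-[(4-methoxybenzyloxy)methyl]-4-methylidene-5-oxooxolan-2-yl}-2-methyloxiran-2-yl]pentanoate
Conditions: HF·pyridine, pyridine, THF, 0 °C → rt
Reagents that add atoms: none
Why: Buffered HF·pyridine cleaves the secondary silyl ether without touching the PMB ether, enol acetate, lactone or epoxide.

**Step 14**
Reactants: 24 C1 alcohol
Product: 25 methyl (2Z)-2-(acetoxymethylidene)-3-bromo-5-[(2R,3S)-3-{(2S,3R)-3-[(4-methoxybenzyloxy)methyl]-4-methylidene-5-oxooxolan-2-yl}-2-methyloxiran-2-yl]pentanoate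
Conditions: CBr4, PPh3, 2,6-lutidine (cat.), CH2Cl2, 0 °C
Reagents that add atoms: carbon tetrabromide, BrC(Br)(Br)Br
Why: Appel reaction in which the alkoxyphosphonium ion is displaced by bromide under neutral conditions; C1 epimers or any allylically transposed bromide converge later on the same allylchromium.

**Step 15**
Reactants: 25 bromide
Product: 26 methyl (2Z)-2-(acetoxymethylidene)-3-bromo-5-[(2R,3S)-3-{(2S,3R)-3-(hydroxymethyl)-4-methylidene-5-oxooxolan-2-yl}-2-methyloxiran-2-yl]pentanoate
Conditions: DDQ, CH2Cl2/pH 7 buffer, 0 °C → rt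
Reagents that add atoms: none
Why: Oxidative PMB cleavage by DDQ (benzylic hydride abstraction, hydrolysis of the oxocarbenium ion) is orthogonal to the bromide, enol acetate and epoxide.

**Step 16**
Reactants: 26 C8 alcohol
Product: 27 methyl (2Z)-2-(acetoxymethylidene)-3-bromo-5-[(2R,3S)-3-{(2S,3S)-3-formyl-4-methylidene-5-oxooxolan-2-yl}-2-methyloxiran-2-yl]pentanoate (C8 aldehyde; same spatial arrangement at C7, the descriptor changes because C8 is now CHO)
Conditions: Dess–Martin periodinane, pyridine, CH2Cl2, 0 °C; used crude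
Reagents that add atoms: none
Why: Dess–Martin oxidation under buffered, non-enolising conditions should give the aldehyde without epimerisation at C7 or migration of the exocyclic alkene into conjugation.

**Step 17**
Reactants: 27 C8 aldehyde with C1 bromide and enol acetate
Product: 29 (1(10)E,4R,5S,6S,7R,8S,9S)-9-acetoxy-4,5-epoxy-8-hydroxy-14-methoxy-14-oxogermacra-1(10),11(13)-dien-12,6-olide (8-de(methacryloyl) target), via allylchromium dichloride 28 (not isolated)
Conditions: CrCl2 (6 equiv), THF, 25 °C, syringe-pump addition of 27 (final ca. 2 mM); pH 7 buffer, 0 °C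
Reagents that add atoms: none
Why: Proposed new method: divalent chromium reduces the allylic C1–Br bond in two one-electron steps to a trivalent allylchromium bound at C1, and its acetoxy-bearing γ-carbon C9 attacks the chromium-bound C8 aldehyde through a six-membered chair with shift of the double bond to C1=C10; the closest known reactions are the CrCl2-mediated additions of 3-bromopropenyl esters (γ-acyloxyallyl chromium) to aldehydes and the CrCl2-mediated closures of ten-membered rings from allylic bromide aldehydes, including those with 2-(bromomethyl)acrylates. The ten-membered ring closes by an intramolecular γ-selective (SE2') carbonyl allylation in which all three allyl carbons become ring atoms. C9 is set by the enol acetate geometry, since the acetoxy group cis to C1 sits axial in the chair and gives the threo (syn) C8/C9 pair; C8 is set by the C7 stereocentre, because the tether through the trans-lactone delivers C9 to the aldehyde face flanked by C6 with the C7–C11 bond antiperiplanar (Felkin–Anh). The C1=C10 geometry follows from C2 lying axial on C1, which avoids allylic strain with the C10 ester and is the orientation the six-atom tether allows, so C2 ends cis to C9. The step needs γ- over α-attack, threo over erythro and ring closure over intermolecular coupling; the acetoxy terminus, the defined enol acetate, the lactone–epoxide tether and slow addition should secure these, and both C1 epimers of 27 converge on the same allylchromium.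

**Step 18**
Reactants: 29 8-de(methacryloyl) target
Product: 30 target CNP0153978.8, methyl (1(10)E,4R,5S,6S,7R,8S,9S)-9-acetoxy-4,5-epoxy-8-(methacryloyloxy)-12,6-olidogermacra-1(10),11(13)-dien-14-oate
Conditions: methacrylic anhydride, Et3N, DMAP (cat.), CH2Cl2, 0 °C
Reagents that add atoms: methacrylic anhydride, CC(=C)C(=O)OC(=O)C(C)=C
Why: DMAP-catalysed acylation of the secondary C8 alcohol, run cold with excess anhydride so that esterification outruns acetyl migration from O9 or lactonisation onto the C14 ester.

**Compound list**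
1 | prop-2-yn-1-ol | C#CCO | starting material
2 | 1-methoxy-4-[(prop-2-yn-1-yloxy)methyl]benzene | COc1ccc(COCC#C)cc1 | intermediate
3 | lithium acetylide of 2 | [Li]C#CCOCc1ccc(OC)cc1 | intermediate
4 | methyl 4-[(4-methoxybenzyl)oxy]but-2-ynoate | COC(=O)C#CCOCc1ccc(OC)cc1 | intermediate
5 | methyl (2E)-2-(diisobutylalumanyl)-4-[(4-methoxybenzyl)oxy]but-2-enoate (CH2OPMB cis to CO2Me) | COC(=O)/C(=C\COCc1ccc(OC)cc1)[Al](CC(C)C)CC(C)C | intermediate
6 | methyl (2Z)-4-[(4-methoxybenzyl)oxy]-2-[(4,4,5,5-tetramethyl-1,3,2-dioxaborolan-2-yl)methyl]but-2-enoate | COC(=O)/C(=C\COCc1ccc(OC)cc1)CB1OC(C)(C)C(C)(C)O1 | intermediate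
7 | nerol | CC(C)=CCC/C(C)=C\CO | starting material
8 | (2S,3R)-2,3-epoxynerol | OC[C@@H]1O[C@]1(C)CCC=C(C)C | intermediate
9 | triethylsilyl ether of 8 | CC[Si](CC)(CC)OC[C@@H]1O[C@]1(C)CCC=C(C)C | intermediate
10 | secondary ozonide (1,2,4-trioxolane) of 9 | CC[Si](CC)(CC)OC[C@@H]1O[C@]1(C)CCC1OOC(C)(C)O1 | intermediate
11 | 3-[(2R,3S)-2-methyl-3-(triethylsilyloxymethyl)oxiran-2-yl]propanal | CC[Si](CC)(CC)OC[C@@H]1O[C@]1(C)CCC=O | intermediate
12 | methyl acetate | CC(=O)OC | starting material
13 | lithium enolate of methyl acetate | [Li]OC(=C)OC | intermediate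
14 | methyl 3-hydroxy-5-[(2R,3S)-2-methyl-3-(triethylsilyloxymethyl)oxiran-2-yl]pentanoate (C3 epimers) | CC[Si](CC)(CC)OC[C@@H]1O[C@]1(C)CCC(O)CC(=O)OC | intermediate
15 | tert-butyldimethylsilyl ether of 14 | CC[Si](CC)(CC)OC[C@@H]1O[C@]1(C)CCC(O[Si](C)(C)C(C)(C)C)CC(=O)OC | intermediate
16 | methyl formate | COC=O | starting material
17 | lithium enolate of 15 | CC[Si](CC)(CC)OC[C@@H]1O[C@]1(C)CCC(O[Si](C)(C)C(C)(C)C)C=C(O[Li])OC | intermediate
18 | 2-formyl derivative of 15 (formyl/enol tautomers) | CC[Si](CC)(CC)OC[C@@H]1O[C@]1(C)CCC(O[Si](C)(C)C(C)(C)C)C(C=O)C(=O)OC | intermediate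
19 | (2E)-enol acetate of 18, acetoxy cis to C1 | CC[Si](CC)(CC)OC[C@@H]1O[C@]1(C)CCC(O[Si](C)(C)C(C)(C)C)/C(C(=O)OC)=C\OC(C)=O | intermediate
20 | alkoxydimethylsulfonium chloride from 19 | C[S+](C)OC[C@@H]1O[C@]1(C)CCC(O[Si](C)(C)C(C)(C)C)/C(C(=O)OC)=C\OC(C)=O.[Cl-] | intermediate
21 | (2R,3R)-epoxy aldehyde at C6 with the C1 silyl ether and enol acetate | O=C[C@@H]1O[C@]1(C)CCC(O[Si](C)(C)C(C)(C)C)/C(C(=O)OC)=C\OC(C)=O | intermediate
22 | pinacol borate of the anti C6/C7 homoallylic alcohol | COc1ccc(COC[C@@H](C(=C)C(=O)OC)[C@H](OB3OC(C)(C)C(C)(C)O3)[C@@H]2O[C@]2(C)CCC(O[Si](C)(C)C(C)(C)C)/C(C(=O)OC)=C\OC(C)=O)cc1 | intermediate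
23 | (4R,5S,6S,7R) trans α-methylene lactone with 8-O-PMB and 1-O-TBS | COc1ccc(COC[C@H]2C(=C)C(=O)O[C@@H]2[C@@H]2O[C@]2(C)CCC(O[Si](C)(C)C(C)(C)C)/C(C(=O)OC)=C\OC(C)=O)cc1 | intermediate
24 | C1 alcohol from 23 | COc1ccc(COC[C@H]2C(=C)C(=O)O[C@@H]2[C@@H]2O[C@]2(C)CCC(O)/C(C(=O)OC)=C\OC(C)=O)cc1 | intermediate
25 | C1 bromide with (Z)-enol acetate and 8-O-PMB | COc1ccc(COC[C@H]2C(=C)C(=O)O[C@@H]2[C@@H]2O[C@]2(C)CCC(Br)/C(C(=O)OC)=C\OC(C)=O)cc1 | intermediate
26 | C8 alcohol from 25 | OC[C@H]1C(=C)C(=O)O[C@@H]1[C@@H]1O[C@]1(C)CCC(Br)/C(C(=O)OC)=C\OC(C)=O | intermediate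
27 | C8 aldehyde with C1 bromide and (Z)-enol acetate | O=C[C@H]1C(=C)C(=O)O[C@@H]1[C@@H]1O[C@]1(C)CCC(Br)/C(C(=O)OC)=C\OC(C)=O | intermediate
28 | allylchromium dichloride bound at C1 (solvent ligands omitted) | O=C[C@H]1C(=C)C(=O)O[C@@H]1[C@@H]1O[C@]1(C)CCC([Cr](Cl)Cl)/C(C(=O)OC)=C\OC(C)=O | intermediate
29 | 8-de(methacryloyl) target with free C8 hydroxyl | O[C@H]1[C@H]2C(=C)C(=O)O[C@@H]2[C@@H]2O[C@]2(C)CC/C=C(/C(=O)OC)[C@@H]1OC(C)=O | intermediate
30 | CNP0153978.8 | C=C(C)C(=O)O[C@H]1[C@H]2C(=C)C(=O)O[C@@H]2[C@@H]2O[C@]2(C)CC/C=C(/C(=O)OC)[C@@H]1OC(C)=O | target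

**Step count:** 18 steps in total; longest linear sequence 15 steps (steps 4–18, from nerol).

**Steps most likely to fail**

1. Step 17 (ring closure). The allylchromium may add through C1 instead of C9, or may lose its enol acetate geometry by metal migration before it cyclises and so give the erythro pair. It may also couple between molecules, the aldehyde may epimerise at C7, and the new alkoxide may take over the C9 acetyl or lactonise onto the C14 ester. The fallback closes the ring at C9–C10 by a Nozaki–Hiyama–Kishi vinyl iodide–aldehyde macrocyclisation and sets out from aldehyde 11. A Wittig reaction with Ph3P=C(I)CO2Me should give the (Z)-2-iodo enoate F1. Swern oxidation of the primary silyl ether as in step 11 should give the epoxy aldehyde F2, and allylboration with 6 as in step 12 the trans lactone F3. DDQ should give the primary alcohol F4 and Dess–Martin oxidation the C8 aldehyde F5. Vinylmagnesium bromide at −78 °C, followed by methacrylic anhydride on the alkoxide, should give the allylic methacrylate F6 (Felkin–Anh addition, C8 epimers separated). Ozonolysis of the vinyl group, the least electron-poor alkene, should give the C9 aldehyde F7. CrCl2 with catalytic NiCl2 in DMF/THF at high dilution should then close the ring to the 9-hydroxy compound F8, and acetylation (Ac2O, DMAP) comes back to the route at 30.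

2. Step 12 (allylboration and lactonisation). Attack may occur on both aldehyde faces, because an E-type reagent erodes Felkin–Anh control; the ester-deactivated boronate may add slowly; and the borate may close incompletely. The fallback replaces substrate control by double stereodifferentiation and sets out from 6. Periodate cleavage of the pinacol (NaIO4, NH4OAc, aqueous acetone) should give the allylboronic acid F9. Esterification with (R,R)-diisopropyl tartrate (MgSO4) should give the tartrate boronate F10. This reagent class adds to the si face of aldehydes, the face the Felkin–Anh model already prefers here, through the same chair. Reaction with 21 in toluene over 4 Å molecular sieves at −78 → −20 °C, then warming to close the lactone, comes back to the route at 23.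

3. Step 14 (bromination). The acetyl group may migrate from the enol oxygen to the free C1 hydroxyl, the activated alcohol may eliminate to a diene, and the labile bromide may be lost in the two steps that follow. The fallback makes the C1 oxygen itself the leaving group and sets out from 24. ClP(O)(OEt)2 with N-methylimidazole should give the allylic diethyl phosphate F11. DDQ and then Dess–Martin oxidation, as in steps 15 and 16, should give the alcohol F12 and the aldehyde F13. CrCl2 with catalytic LiI in DMPU/THF, the known way to allylchromium reagents from allylic phosphates by way of the allylic iodide, should then give the same allylchromium 28 and come back to the route at 29.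

**Further compounds**
F1 | step 17 | methyl (2Z)-2-iodo-5-[(2R,3S)-2-methyl-3-(triethylsilyloxymethyl)oxiran-2-yl]pent-2-enoate | CC[Si](CC)(CC)OC[C@@H]1O[C@]1(C)CC/C=C(\I)C(=O)OC
F2 | step 17 | methyl (2Z)-5-[(2R,3R)-3-formyl-2-methyloxiran-2-yl]-2-iodopent-2-enoate | O=C[C@@H]1O[C@]1(C)CC/C=C(\I)C(=O)OC
F3 | step 17 | trans α-methylene lactone with 8-O-PMB and the (Z)-2-iodo enoate chain | COc1ccc(COC[C@H]2C(=C)C(=O)O[C@@H]2[C@@H]2O[C@]2(C)CC/C=C(\I)C(=O)OC)cc1
F4 | step 17 | C8 alcohol from F3 | OC[C@H]1C(=C)C(=O)O[C@@H]1[C@@H]1O[C@]1(C)CC/C=C(\I)C(=O)OC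
F5 | step 17 | C8 aldehyde from F4 | O=C[C@H]1C(=C)C(=O)O[C@@H]1[C@@H]1O[C@]1(C)CC/C=C(\I)C(=O)OC
F6 | step 17 | C8 vinyl carbinol methacrylate | C=C(C)C(=O)O[C@H](C=C)[C@H]1C(=C)C(=O)O[C@@H]1[C@@H]1O[C@]1(C)CC/C=C(\I)C(=O)OC
F7 | step 17 | C9 aldehyde with 8-O-methacrylate and the vinyl iodide | C=C(C)C(=O)O[C@H](C=O)[C@H]1C(=C)C(=O)O[C@@H]1[C@@H]1O[C@]1(C)CC/C=C(\I)C(=O)OC
F8 | step 17 | 9-de(acetyl) target with free C9 hydroxyl | C=C(C)C(=O)O[C@H]1[C@H]2C(=C)C(=O)O[C@@H]2[C@@H]2O[C@]2(C)CC/C=C(/C(=O)OC)[C@@H]1O
F9 | step 12 | {(2Z)-2-(methoxycarbonyl)-4-[(4-methoxybenzyl)oxy]but-2-en-1-yl}boronic acid | COC(=O)/C(=C\COCc1ccc(OC)cc1)CB(O)O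
F10 | step 12 | (R,R)-diisopropyl tartrate ester of F9 | COC(=O)/C(=C\COCc1ccc(OC)cc1)CB2O[C@@H](C(=O)OC(C)C)[C@H](C(=O)OC(C)C)O2
F11 | step 14 | C1 diethyl phosphate of 24 | COc1ccc(COC[C@H]2C(=C)C(=O)O[C@@H]2[C@@H]2O[C@]2(C)CCC(OP(=O)(OCC)OCC)/C(C(=O)OC)=C\OC(C)=O)cc1
F12 | step 14 | C8 alcohol with the C1 diethyl phosphate | OC[C@H]1C(=C)C(=O)O[C@@H]1[C@@H]1O[C@]1(C)CCC(OP(=O)(OCC)OCC)/C(C(=O)OC)=C\OC(C)=O
F13 | step 14 | C8 aldehyde with the C1 diethyl phosphate | O=C[C@H]1C(=C)C(=O)O[C@@H]1[C@@H]1O[C@]1(C)CCC(OP(=O)(OCC)OCC)/C(C(=O)OC)=C\OC(C)=O
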